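**Strategy.** The target is an unbranched, stereocenter-free C21 acyl chain whose only reactive site is the ester carbonyl C1; the benzene ring of the 2-phenylethyl group is a spectator. Everything rests on forming the unactivated CH2–CH2 bond C12–C13 of the chain, eleven carbons from C1, by copper-catalysed sp3–sp3 cross-coupling. In one operation nonylmagnesium bromide (C13–C21) is joined to 2-phenylethyl 12-bromododecanoate (C1–C12, ester already complete), which gives the target directly as the last step. The key step exploits the long methylene spacer between C12–Br and the C1 carbonyl, which lets the cuprate select the primary bromide over the ester.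

Key step: step 2

Remark: nonylmagnesium bromide is taken as the commercial ethereal solution and titrated before use. The target has no stereocenter, so no stereocontrol is needed.

**Step 1**
Reactants: 1 12-bromododecanoic acid; 2 2-phenylethanol
Product: 3 2-phenylethyl 12-bromododecanoate
Conditions: TsOH·H2O (5 mol%), 2 (1.2 equiv), toluene, reflux, Dean–Stark
Reagents that add atoms: none
Why: Fischer esterification driven to completion by azeotropic removal of water; the primary alkyl bromide and the non-benzylic primary alcohol should be stable to catalytic sulfonic acid in refluxing toluene.

**Step 2**
Reactants: 3 2-phenylethyl 12-bromododecanoate; 4 nonylmagnesium bromide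
Product: 5 phenylethyl n-heneicosanoate (2-phenylethyl heneicosanoate)
Conditions: Li2CuCl4 (3 mol%), NMP (4 equiv), THF, 0 °C to rt, slow addition of 4 (1.15 equiv, 1 M in Et2O); then aq NH4Cl
Reagents that add atoms: none
Why: Kochi-type copper-catalysed alkyl–alkyl cross-coupling of a Grignard reagent with a primary alkyl bromide: Li2CuCl4 is reduced by 4 to a copper(I) species that forms a nonylcuprate, which attacks the primary C12–Br carbon of 3 in an SN2-type oxidative addition and then forms the C12–C13 bond by reductive elimination from copper(III), releasing MgBr2. The closest known reaction type is the NMP-promoted Cu-catalysed coupling of alkylmagnesium halides with ω-functionalised primary alkyl bromides, a reaction class known to tolerate ester groups. No ring is closed and no stereocenter is formed. The step needs chemoselectivity for the C–Br carbon over the ester carbonyl and cross-coupling over homo-coupling; the unhindered primary bromide, eleven carbons from the carbonyl, should react with the cuprate far faster than 4 adds uncatalysed to the ester, and slow addition of 4 into the mixture of 3, catalyst and NMP keeps the concentration of free Grignard reagent low.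

**Compound list**
1 | 12-bromododecanoic acid | OC(=O)CCCCCCCCCCCBr | starting material
2 | 2-phenylethanol | OCCc1ccccc1 | starting material
3 | 2-phenylethyl 12-bromododecanoate | BrCCCCCCCCCCCC(=O)OCCc1ccccc1 | intermediate
4 | nonylmagnesium bromide | CCCCCCCCC[Mg]Br | starting material
5 | phenylethyl n-heneicosanoate (2-phenylethyl heneicosanoate) | CCCCCCCCCCCCCCCCCCCCC(=O)OCCc1ccccc1 | target

**Total step count:** 2
**Longest linear sequence:** 2 steps (1 → 3 → 5)

**Steps most likely to fail** (the route has only two steps, so both are ranked)

1. Step 2 (key step). The Grignard reagent may add to the ester carbonyl or enolise it in competition with the copper-catalysed substitution. Homo-coupling, or reduction of the bromide by β-hydride pathways, may also erode the cross-coupling. Fallback, setting out from 3: 1-nonene is hydroborated with 9-BBN (THF, 0 °C to rt) to give B-nonyl-9-borabicyclo[3.3.1]nonane F1. This is coupled in the same flask with 3 by a B-alkyl Suzuki–Miyaura reaction for alkyl bromides bearing β-hydrogens (Pd(OAc)2, PCy3, K3PO4·H2O, THF, rt). The organoborane does not attack esters, and the same C12–C13 bond is formed; the fallback comes back to the route at 5.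

2. Step 1. The equilibrium esterification may stall, or the acid catalyst may promote self-etherification or dehydration of 2-phenylethanol on prolonged heating. Fallback, setting out from 1: the acid is activated irreversibly with oxalyl chloride (cat. DMF, CH2Cl2, 0 °C to rt) to give 12-bromododecanoyl chloride F2. This is acylated onto 2 with pyridine in CH2Cl2 at 0 °C to rt; the fallback comes back to the route at 3.

**Further compounds**
F1 | step 2 | B-nonyl-9-borabicyclo[3.3.1]nonane | CCCCCCCCCB1C2CCCC1CCC2
F2 | step 1 | 12-bromododecanoyl chloride | ClC(=O)CCCCCCCCCCCBr
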